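**Retrosynthetic overview**
- The last bond made is the ether between ring C (its C2 oxygen) and ring D (C1), by Cu-catalysed coupling of the hindered ring C phenol of trimer ABC with the ring D bromide of tetramer DEFG; global hydrogenolysis of eighteen benzyl ethers follows.
- The strategy rests on ring B: oxygens at C1 (to ring A), C3 and C5 (free OH) in the phloroglucinol pattern plus a fourth at C4 (to ring C), which is the pattern of a 2-aryloxy-3,5-dioxohexanoate folded by Claisen condensation. Ring B is therefore built, not coupled: the methyl carbon of a 2-aryloxy-3-oxo-5-aryloxyhex-4-enoate attacks the ester carbon and forms the C5–C6 bond of ring B.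
- Both hindered ethers of ring B are made before the ring exists: ring A enters as an aryl enol ether (oxa-Michael addition to methyl but-2-ynoate), and the tri-ortho-substituted ring B–O–ring C ether is made by SN2 on methyl bromoacetate; a bromine on ring C is later exchanged for the hydroxyl that carries ring D.
- Ring F has the same oxygen pattern and is built the same way from the ring G oxyacetate and the hindered ring E phenol; that phenol comes from Ullmann coupling of 3,4,5-tris(benzyloxy)phenol with a bromo-iodo ring D unit, formylation and Baeyer–Villiger oxidation.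
- Order of ring formation: rings A, C, D, E and G are bought as arenes; ring B is formed in step 9 and ring F in step 22.

Key step: step 9

Assumption: compounds 1, 8 and 21 are taken as catalogue compounds; the target has no stereocentre, and keto esters 15 and 33 are racemic at C2, a centre that disappears on aromatisation.

**Route**

Step 1
Reactants: 1 1,3,5-tris(benzyloxy)benzene
Product: 2 2,4,6-tris(benzyloxy)benzaldehyde
Conditions: POCl3, DMF, 0 °C to 50 °C; then ice-water
Reagents that add atoms: N,N-dimethylformamide, CN(C)C=O; water, O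
Why: Vilsmeier–Haack formylation; the three free ring positions are equivalent and each is ortho/para to three benzyloxy groups, so a single aldehyde should form after hydrolysis of the iminium salt.

Step 2
Reactants: 2 2,4,6-tris(benzyloxy)benzaldehyde
Product: 4 2,4,6-tris(benzyloxy)phenol, via aryl formate 3 (not isolated)
Conditions: mCPBA, CH2Cl2, 0 °C to rt; aq. NaHCO3 wash; then K2CO3 (cat.), MeOH, rt, under argon
Reagents that add atoms: 3-chloroperoxybenzoic acid, O=C(OO)c1cccc(Cl)c1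
Why: Baeyer–Villiger (Dakin-type) oxidation; the electron-rich aryl group migrates in the Criegee adduct to give formate 3, which is methanolysed to the phenol.

Step 3
Reactants: 4 2,4,6-tris(benzyloxy)phenol; 5 methyl but-2-ynoate
Product: 6 methyl (E)-3-[2,4,6-tris(benzyloxy)phenoxy]but-2-enoate
Conditions: K2CO3 (0.5 equiv), DMF, 70 °C
Reagents that add atoms: none
Why: Base-catalysed oxa-Michael addition of the phenoxide to the ynoate; the addition is reversible under these conditions and should settle on the more stable (E)-enol ether, with the aryloxy group trans to the ester and the methyl group cis to the carbonyl.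

Step 4
Reactants: 6 methyl (E)-3-[2,4,6-tris(benzyloxy)phenoxy]but-2-enoate
Product: 7 (E)-3-[2,4,6-tris(benzyloxy)phenoxy]but-2-enoic acid
Conditions: LiOH, THF–H2O, 40 °C; then cold 1 M HCl to pH 3
Reagents that add atoms: lithium hydroxide, [Li+].[OH-]
Why: Saponification (acyl–oxygen cleavage); hydroxide should attack the ester carbonyl in preference to the fully substituted, shielded β-carbon, and cold dilute acid frees the acid without hydrolysing the enol ether.

Step 5
Reactants: 8 3,4,5-tris(benzyloxy)benzaldehyde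
Product: 10 3,4,5-tris(benzyloxy)phenol, via aryl formate 9 (not isolated)
Conditions: mCPBA, CH2Cl2, 0 °C to rt; aq. NaHCO3 wash; then K2CO3 (cat.), MeOH, rt
Reagents that add atoms: 3-chloroperoxybenzoic acid, O=C(OO)c1cccc(Cl)c1
Why: Baeyer–Villiger oxidation; the para-benzyloxy group favours aryl over hydride migration, and the formate 9 is cleaved by methanolysis.

Step 6
Reactants: 10 3,4,5-tris(benzyloxy)phenol
Product: 11 3,4,5-tris(benzyloxy)-2-bromophenol
Conditions: NBS (1.0 equiv), CH2Cl2, −78 °C to 0 °C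
Reagents that add atoms: N-bromosuccinimide, O=C1CCC(=O)N1Br
Why: Electrophilic aromatic bromination ortho to the free phenol; the para position is blocked and the two ortho positions are equivalent, so one equivalent of reagent at low temperature should give the monobromide.

Step 7
Reactants: 11 3,4,5-tris(benzyloxy)-2-bromophenol; 12 methyl bromoacetate
Product: 13 methyl 2-[3,4,5-tris(benzyloxy)-2-bromophenoxy]acetate
Conditions: K2CO3, acetone, reflux
Reagents that add atoms: none
Why: Williamson ether synthesis (SN2 at a primary α-halo ester); this forms the future tri-ortho-substituted ring B–O–ring C ether at an sp3 carbon.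

Step 8
Reactants: 7 (E)-3-[2,4,6-tris(benzyloxy)phenoxy]but-2-enoic acid; 13 methyl 2-[3,4,5-tris(benzyloxy)-2-bromophenoxy]acetate
Product: 15 methyl (E)-2-[3,4,5-tris(benzyloxy)-2-bromophenoxy]-3-oxo-5-[2,4,6-tris(benzyloxy)phenoxy]hex-4-enoate (racemic), via acyl imidazole 14 (not isolated)
Conditions: 7, 1,1'-carbonyldiimidazole, THF, rt; solution added to 13 + LiN(SiMe3)2 (3.2 equiv), THF, −78 °C to −40 °C; then AcOH
Reagents that add atoms: none
Why: Crossed Claisen-type C-acylation of a lithium ester enolate by an acyl imidazole; the chelated α-aryloxy enolate should add to the acyl carbon at low temperature, and the extra base covers the liberated imidazole and the more acidic β-keto ester product.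

Step 9
Reactants: 15 methyl (E)-2-[3,4,5-tris(benzyloxy)-2-bromophenoxy]-3-oxo-5-[2,4,6-tris(benzyloxy)phenoxy]hex-4-enoate (racemic)
Product: 16 2-[3,4,5-tris(benzyloxy)-2-bromophenoxy]-5-[2,4,6-tris(benzyloxy)phenoxy]benzene-1,3-diol
Conditions: LiN(SiMe3)2 (4 equiv), THF, −78 °C to rt; then 1 M HCl
Reagents that add atoms: none
Why: The base first removes the C2 proton between ester and ketone and then, being in excess, a proton of the C6 methyl group, which is vinylogous to the C3 ketone; the methylene terminus of this dianion attacks the ester carbon (C1 of the chain), methoxide leaves and the cyclohexenedione enolises, so the C5–C6 bond of ring B is formed and ring B is closed and aromatised in one operation. The closest known reaction type is the Claisen (Dieckmann-type) cyclisation of 3,5-dioxohexanoate triketide esters and of their enol ethers to phloroglucinols. Ring B closes in the 6-exo-trig mode, the methyl carbon attacking the exocyclic ester C=O. No stereocentre is formed, and the racemic C2 centre of 15 becomes an sp2 ring carbon. The step needs C- rather than O-acylation and must avoid retro-Claisen cleavage and loss of the ring A phenoxide: the C5 oxygen is fixed as an aryl enol ether so no enol oxygen can lactonise to a pyrone, the (E)-geometry holds the methyl group cis to the keto ester chain, the silylamide is non-nucleophilic, and the planar dienolate required for closure keeps the C5–O bond orthogonal to the π system. Rotation about C4–C5 in the dienolate should also let any minor (Z)-isomer converge on the same product.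

Step 10
Reactants: 16 2-[3,4,5-tris(benzyloxy)-2-bromophenoxy]-5-[2,4,6-tris(benzyloxy)phenoxy]benzene-1,3-diol
Product: 17 1,3-bis(benzyloxy)-2-[3,4,5-tris(benzyloxy)-2-bromophenoxy]-5-[2,4,6-tris(benzyloxy)phenoxy]benzene
Conditions: BnBr, K2CO3, DMF, 40 °C
Reagents that add atoms: benzyl bromide, BrCc1ccccc1
Why: Williamson benzylation of the two resorcinol hydroxyls, which puts ring B in the same protecting group as the rest.

Step 11
Reactants: 17 1,3-bis(benzyloxy)-2-[3,4,5-tris(benzyloxy)-2-bromophenoxy]-5-[2,4,6-tris(benzyloxy)phenoxy]benzene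
Product: 20 2,3,4-tris(benzyloxy)-6-{2,6-bis(benzyloxy)-4-[2,4,6-tris(benzyloxy)phenoxy]phenoxy}phenol, via aryllithium 18 (not isolated), via dimethyl arylboronate 19 (not isolated)
Conditions: n-BuLi, THF, −78 °C; B(OMe)3, −78 °C to 0 °C; then AcOH, 30% H2O2, 0 °C to rt
Reagents that add atoms: hydrogen peroxide, OO
Why: Bromine–lithium exchange (the aryllithium is stabilised by two ortho oxygens), borylation and oxidative 1,2-aryl migration from boron to oxygen; none of these stages touches benzyl or diaryl ethers at low temperature.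

Step 12
Reactants: 21 4-bromo-2-methoxyphenol
Product: 22 4-bromo-2-iodo-6-methoxyphenol
Conditions: NIS, TsOH (cat.), MeCN, rt
Reagents that add atoms: N-iodosuccinimide, O=C1CCC(=O)N1I
Why: Electrophilic aromatic iodination directed by the free phenol to its only open ortho position, the para position being held by bromine.

Step 13
Reactants: 22 4-bromo-2-iodo-6-methoxyphenol
Product: 23 5-bromo-3-iodobenzene-1,2-diol
Conditions: BBr3, CH2Cl2, −78 °C to rt; then H2O
Reagents that add atoms: none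
Why: Lewis acid cleavage of the aryl methyl ether by BBr3; aryl halides are inert to it.

Step 14
Reactants: 23 5-bromo-3-iodobenzene-1,2-diol
Product: 24 1,2-bis(benzyloxy)-5-bromo-3-iodobenzene
Conditions: BnBr, K2CO3, DMF, rt, under argon
Reagents that add atoms: benzyl bromide, BrCc1ccccc1
Why: Williamson benzylation of the catechol gives the ring D unit, with iodine at the future ring E ether carbon and bromine at the future ring C ether carbon.

Step 15
Reactants: 10 3,4,5-tris(benzyloxy)phenol; 24 1,2-bis(benzyloxy)-5-bromo-3-iodobenzene (1.2 equiv)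
Product: 25 1,2-bis(benzyloxy)-5-bromo-3-[3,4,5-tris(benzyloxy)phenoxy]benzene
Conditions: CuI (10 mol%), picolinic acid (20 mol%), K3PO4, DMSO, 80 °C
Reagents that add atoms: none
Why: Ullmann-type Cu-catalysed diaryl ether synthesis with an unhindered phenol; the C–I bond should react well before the C–Br bond, so the bromide is kept for the final union.

Step 16
Reactants: 25 1,2-bis(benzyloxy)-5-bromo-3-[3,4,5-tris(benzyloxy)phenoxy]benzene
Product: 26 2,3,4-tris(benzyloxy)-6-[2,3-bis(benzyloxy)-5-bromophenoxy]benzaldehyde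
Conditions: POCl3, DMF, 0 °C to 50 °C; then ice-water
Reagents that add atoms: N,N-dimethylformamide, CN(C)C=O; water, O
Why: Vilsmeier–Haack formylation should occur on ring E, whose two equivalent free positions are each ortho/para to three oxygens; the free positions of ring D have only two such oxygens and a flanking bromine.

Step 17
Reactants: 26 2,3,4-tris(benzyloxy)-6-[2,3-bis(benzyloxy)-5-bromophenoxy]benzaldehyde
Product: 28 2,3,4-tris(benzyloxy)-6-[2,3-bis(benzyloxy)-5-bromophenoxy]phenol, via aryl formate 27 (not isolated)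
Conditions: mCPBA, CH2Cl2, 0 °C to rt; aq. NaHCO3 wash; then K2CO3 (cat.), MeOH, rt
Reagents that add atoms: 3-chloroperoxybenzoic acid, O=C(OO)c1cccc(Cl)c1
Why: Baeyer–Villiger oxidation of a benzaldehyde carrying two ortho oxygens and a para oxygen, followed by methanolysis of formate 27, gives the hindered ring E phenol while the ring D bromide is untouched.

Step 18
Reactants: 28 2,3,4-tris(benzyloxy)-6-[2,3-bis(benzyloxy)-5-bromophenoxy]phenol; 5 methyl but-2-ynoate
Product: 29 methyl (E)-3-{2,3,4-tris(benzyloxy)-6-[2,3-bis(benzyloxy)-5-bromophenoxy]phenoxy}but-2-enoate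
Conditions: K2CO3 (0.5 equiv), DMF, 70 °C
Reagents that add atoms: none
Why: Base-catalysed oxa-Michael addition as in step 3, expected to give the thermodynamic (E)-enol ether.

Step 19
Reactants: 29 methyl (E)-3-{2,3,4-tris(benzyloxy)-6-[2,3-bis(benzyloxy)-5-bromophenoxy]phenoxy}but-2-enoate
Product: 30 (E)-3-{2,3,4-tris(benzyloxy)-6-[2,3-bis(benzyloxy)-5-bromophenoxy]phenoxy}but-2-enoic acid
Conditions: LiOH, THF–H2O, 40 °C; then cold 1 M HCl to pH 3
Reagents that add atoms: lithium hydroxide, [Li+].[OH-]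
Why: Saponification as in step 4, with attack at the ester carbonyl rather than the shielded β-carbon.

Step 20
Reactants: 10 3,4,5-tris(benzyloxy)phenol; 12 methyl bromoacetate
Product: 31 methyl 2-[3,4,5-tris(benzyloxy)phenoxy]acetate
Conditions: K2CO3, acetone, reflux
Reagents that add atoms: none
Why: Williamson ether synthesis (SN2); this forms the future hindered ring F–O–ring G ether at an sp3 carbon.

Step 21
Reactants: 30 (E)-3-{2,3,4-tris(benzyloxy)-6-[2,3-bis(benzyloxy)-5-bromophenoxy]phenoxy}but-2-enoic acid; 31 methyl 2-[3,4,5-tris(benzyloxy)phenoxy]acetate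
Product: 33 methyl (E)-5-{2,3,4-tris(benzyloxy)-6-[2,3-bis(benzyloxy)-5-bromophenoxy]phenoxy}-3-oxo-2-[3,4,5-tris(benzyloxy)phenoxy]hex-4-enoate (racemic), via acyl imidazole 32 (not isolated)
Conditions: 30, 1,1'-carbonyldiimidazole, THF, rt; solution added to 31 + LiN(SiMe3)2 (3.2 equiv), THF, −78 °C to −40 °C; then AcOH
Reagents that add atoms: none
Why: Crossed Claisen-type C-acylation of the lithium ester enolate by the acyl imidazole, as in step 8; the aryl bromide is inert to the silylamide base.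

Step 22
Reactants: 33 methyl (E)-5-{2,3,4-tris(benzyloxy)-6-[2,3-bis(benzyloxy)-5-bromophenoxy]phenoxy}-3-oxo-2-[3,4,5-tris(benzyloxy)phenoxy]hex-4-enoate (racemic)
Product: 34 5-{2,3,4-tris(benzyloxy)-6-[2,3-bis(benzyloxy)-5-bromophenoxy]phenoxy}-2-[3,4,5-tris(benzyloxy)phenoxy]benzene-1,3-diol
Conditions: LiN(SiMe3)2 (4 equiv), THF, −78 °C to rt; then 1 M HCl
Reagents that add atoms: none
Why: The same Claisen cyclisation and aromatisation as in step 9 (dianion formation, 6-exo-trig attack of the methyl carbon on the ester, loss of methoxide, enolisation), here closing ring F with its C1 oxygen on ring E and its C4 oxygen on ring G.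

Step 23
Reactants: 34 5-{2,3,4-tris(benzyloxy)-6-[2,3-bis(benzyloxy)-5-bromophenoxy]phenoxy}-2-[3,4,5-tris(benzyloxy)phenoxy]benzene-1,3-diol
Product: 35 1,3-bis(benzyloxy)-5-{2,3,4-tris(benzyloxy)-6-[2,3-bis(benzyloxy)-5-bromophenoxy]phenoxy}-2-[3,4,5-tris(benzyloxy)phenoxy]benzene
Conditions: BnBr, K2CO3, DMF, 40 °C
Reagents that add atoms: benzyl bromide, BrCc1ccccc1
Why: Williamson benzylation of the two ring F hydroxyls.

Step 24
Reactants: 20 2,3,4-tris(benzyloxy)-6-{2,6-bis(benzyloxy)-4-[2,4,6-tris(benzyloxy)phenoxy]phenoxy}phenol; 35 1,3-bis(benzyloxy)-5-{2,3,4-tris(benzyloxy)-6-[2,3-bis(benzyloxy)-5-bromophenoxy]phenoxy}-2-[3,4,5-tris(benzyloxy)phenoxy]benzene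
Product: 36 octadeca-O-benzyl ether of the target (rings A to G fully assembled)
Conditions: CuI (20 mol%), picolinic acid (40 mol%), K3PO4, DMSO–1,4-dioxane, 105 °C
Reagents that add atoms: none
Why: Ullmann-type Cu-catalysed C–O coupling under conditions developed for doubly ortho-substituted phenols; the bromide sits on the ring D carbon flanked by two hydrogens, so all the steric demand lies on the phenol side.

Step 25
Reactants: 36 octadeca-O-benzyl ether of the target
Product: 37 target CNP0130704.0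
Conditions: H2 (1 atm), Pd(OH)2/C, THF–MeOH, rt; handled under argon
Reagents that add atoms: none
Why: Catalytic hydrogenolysis cleaves all eighteen benzyl ethers and leaves the six diaryl ethers intact.

**Compound list**
1 | 1,3,5-tris(benzyloxy)benzene | c1c(OCc9ccccc9)cc(OCc9ccccc9)cc1OCc9ccccc9 | starting material
2 | 2,4,6-tris(benzyloxy)benzaldehyde | O=Cc1c(OCc9ccccc9)cc(OCc9ccccc9)cc1OCc9ccccc9 | intermediate
3 | 2,4,6-tris(benzyloxy)phenyl formate (not isolated) | O=COc1c(OCc9ccccc9)cc(OCc9ccccc9)cc1OCc9ccccc9 | intermediate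
4 | 2,4,6-tris(benzyloxy)phenol | Oc1c(OCc9ccccc9)cc(OCc9ccccc9)cc1OCc9ccccc9 | intermediate
5 | methyl but-2-ynoate | CC#CC(=O)OC | starting material
6 | methyl (E)-3-[2,4,6-tris(benzyloxy)phenoxy]but-2-enoate | COC(=O)/C=C(\C)Oc1c(OCc9ccccc9)cc(OCc9ccccc9)cc1OCc9ccccc9 | intermediate
7 | (E)-3-[2,4,6-tris(benzyloxy)phenoxy]but-2-enoic acid | OC(=O)/C=C(\C)Oc1c(OCc9ccccc9)cc(OCc9ccccc9)cc1OCc9ccccc9 | intermediate
8 | 3,4,5-tris(benzyloxy)benzaldehyde | O=Cc1cc(OCc9ccccc9)c(OCc9ccccc9)c(OCc9ccccc9)c1 | starting material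
9 | 3,4,5-tris(benzyloxy)phenyl formate (not isolated) | O=COc1cc(OCc9ccccc9)c(OCc9ccccc9)c(OCc9ccccc9)c1 | intermediate
10 | 3,4,5-tris(benzyloxy)phenol | Oc1cc(OCc9ccccc9)c(OCc9ccccc9)c(OCc9ccccc9)c1 | intermediate
11 | 3,4,5-tris(benzyloxy)-2-bromophenol | Oc1cc(OCc9ccccc9)c(OCc9ccccc9)c(OCc9ccccc9)c1Br | intermediate
12 | methyl bromoacetate | COC(=O)CBr | starting material
13 | methyl 2-[3,4,5-tris(benzyloxy)-2-bromophenoxy]acetate | COC(=O)COc1cc(OCc9ccccc9)c(OCc9ccccc9)c(OCc9ccccc9)c1Br | intermediate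
14 | (E)-1-(imidazol-1-yl)-3-[2,4,6-tris(benzyloxy)phenoxy]but-2-en-1-one (acyl imidazole, not isolated) | O=C(/C=C(\C)Oc1c(OCc9ccccc9)cc(OCc9ccccc9)cc1OCc9ccccc9)n1ccnc1 | intermediate
15 | methyl (E)-2-[3,4,5-tris(benzyloxy)-2-bromophenoxy]-3-oxo-5-[2,4,6-tris(benzyloxy)phenoxy]hex-4-enoate (racemic) | COC(=O)C(Oc1cc(OCc9ccccc9)c(OCc9ccccc9)c(OCc9ccccc9)c1Br)C(=O)/C=C(\C)Oc1c(OCc9ccccc9)cc(OCc9ccccc9)cc1OCc9ccccc9 | intermediate
16 | 2-[3,4,5-tris(benzyloxy)-2-bromophenoxy]-5-[2,4,6-tris(benzyloxy)phenoxy]benzene-1,3-diol | Oc1cc(Oc2c(OCc9ccccc9)cc(OCc9ccccc9)cc2OCc9ccccc9)cc(O)c1Oc1cc(OCc9ccccc9)c(OCc9ccccc9)c(OCc9ccccc9)c1Br | intermediate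
17 | 1,3-bis(benzyloxy)-2-[3,4,5-tris(benzyloxy)-2-bromophenoxy]-5-[2,4,6-tris(benzyloxy)phenoxy]benzene | c9ccccc9COc1cc(Oc2c(OCc9ccccc9)cc(OCc9ccccc9)cc2OCc9ccccc9)cc(OCc9ccccc9)c1Oc1cc(OCc9ccccc9)c(OCc9ccccc9)c(OCc9ccccc9)c1Br | intermediate
18 | aryllithium from 17, lithium in place of bromine on ring C (not isolated) | c9ccccc9COc1cc(Oc2c(OCc9ccccc9)cc(OCc9ccccc9)cc2OCc9ccccc9)cc(OCc9ccccc9)c1Oc1cc(OCc9ccccc9)c(OCc9ccccc9)c(OCc9ccccc9)c1[Li] | intermediate
19 | dimethyl arylboronate from 18, B(OMe)2 on ring C (not isolated) | c9ccccc9COc1cc(Oc2c(OCc9ccccc9)cc(OCc9ccccc9)cc2OCc9ccccc9)cc(OCc9ccccc9)c1Oc1cc(OCc9ccccc9)c(OCc9ccccc9)c(OCc9ccccc9)c1B(OC)OC | intermediate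
20 | 2,3,4-tris(benzyloxy)-6-{2,6-bis(benzyloxy)-4-[2,4,6-tris(benzyloxy)phenoxy]phenoxy}phenol | c9ccccc9COc1cc(Oc2c(OCc9ccccc9)cc(OCc9ccccc9)cc2OCc9ccccc9)cc(OCc9ccccc9)c1Oc1cc(OCc9ccccc9)c(OCc9ccccc9)c(OCc9ccccc9)c1O | intermediate
21 | 4-bromo-2-methoxyphenol | COc1cc(Br)ccc1O | starting material
22 | 4-bromo-2-iodo-6-methoxyphenol | COc1cc(Br)cc(I)c1O | intermediate
23 | 5-bromo-3-iodobenzene-1,2-diol | Oc1cc(Br)cc(I)c1O | intermediate
24 | 1,2-bis(benzyloxy)-5-bromo-3-iodobenzene | Brc1cc(I)c(OCc9ccccc9)c(OCc9ccccc9)c1 | intermediate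
25 | 1,2-bis(benzyloxy)-5-bromo-3-[3,4,5-tris(benzyloxy)phenoxy]benzene | Brc1cc(Oc2cc(OCc9ccccc9)c(OCc9ccccc9)c(OCc9ccccc9)c2)c(OCc9ccccc9)c(OCc9ccccc9)c1 | intermediate
26 | 2,3,4-tris(benzyloxy)-6-[2,3-bis(benzyloxy)-5-bromophenoxy]benzaldehyde | Brc1cc(Oc2cc(OCc9ccccc9)c(OCc9ccccc9)c(OCc9ccccc9)c2C=O)c(OCc9ccccc9)c(OCc9ccccc9)c1 | intermediate
27 | 2,3,4-tris(benzyloxy)-6-[2,3-bis(benzyloxy)-5-bromophenoxy]phenyl formate (not isolated) | Brc1cc(Oc2cc(OCc9ccccc9)c(OCc9ccccc9)c(OCc9ccccc9)c2OC=O)c(OCc9ccccc9)c(OCc9ccccc9)c1 | intermediate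
28 | 2,3,4-tris(benzyloxy)-6-[2,3-bis(benzyloxy)-5-bromophenoxy]phenol | Brc1cc(Oc2cc(OCc9ccccc9)c(OCc9ccccc9)c(OCc9ccccc9)c2O)c(OCc9ccccc9)c(OCc9ccccc9)c1 | intermediate
29 | methyl (E)-3-{2,3,4-tris(benzyloxy)-6-[2,3-bis(benzyloxy)-5-bromophenoxy]phenoxy}but-2-enoate | COC(=O)/C=C(\C)Oc1c(OCc9ccccc9)c(OCc9ccccc9)c(OCc9ccccc9)cc1Oc1cc(Br)cc(OCc9ccccc9)c1OCc9ccccc9 | intermediate
30 | (E)-3-{2,3,4-tris(benzyloxy)-6-[2,3-bis(benzyloxy)-5-bromophenoxy]phenoxy}but-2-enoic acid | OC(=O)/C=C(\C)Oc1c(OCc9ccccc9)c(OCc9ccccc9)c(OCc9ccccc9)cc1Oc1cc(Br)cc(OCc9ccccc9)c1OCc9ccccc9 | intermediate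
31 | methyl 2-[3,4,5-tris(benzyloxy)phenoxy]acetate | COC(=O)COc1cc(OCc9ccccc9)c(OCc9ccccc9)c(OCc9ccccc9)c1 | intermediate
32 | (E)-1-(imidazol-1-yl)-3-{2,3,4-tris(benzyloxy)-6-[2,3-bis(benzyloxy)-5-bromophenoxy]phenoxy}but-2-en-1-one (acyl imidazole, not isolated) | O=C(/C=C(\C)Oc1c(OCc9ccccc9)c(OCc9ccccc9)c(OCc9ccccc9)cc1Oc1cc(Br)cc(OCc9ccccc9)c1OCc9ccccc9)n1ccnc1 | intermediate
33 | methyl (E)-5-{2,3,4-tris(benzyloxy)-6-[2,3-bis(benzyloxy)-5-bromophenoxy]phenoxy}-3-oxo-2-[3,4,5-tris(benzyloxy)phenoxy]hex-4-enoate (racemic) | COC(=O)C(Oc1cc(OCc9ccccc9)c(OCc9ccccc9)c(OCc9ccccc9)c1)C(=O)/C=C(\C)Oc1c(OCc9ccccc9)c(OCc9ccccc9)c(OCc9ccccc9)cc1Oc1cc(Br)cc(OCc9ccccc9)c1OCc9ccccc9 | intermediate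
34 | 5-{2,3,4-tris(benzyloxy)-6-[2,3-bis(benzyloxy)-5-bromophenoxy]phenoxy}-2-[3,4,5-tris(benzyloxy)phenoxy]benzene-1,3-diol | Oc1cc(Oc2c(OCc9ccccc9)c(OCc9ccccc9)c(OCc9ccccc9)cc2Oc2cc(Br)cc(OCc9ccccc9)c2OCc9ccccc9)cc(O)c1Oc1cc(OCc9ccccc9)c(OCc9ccccc9)c(OCc9ccccc9)c1 | intermediate
35 | 1,3-bis(benzyloxy)-5-{2,3,4-tris(benzyloxy)-6-[2,3-bis(benzyloxy)-5-bromophenoxy]phenoxy}-2-[3,4,5-tris(benzyloxy)phenoxy]benzene | c9ccccc9COc1cc(Oc2c(OCc9ccccc9)c(OCc9ccccc9)c(OCc9ccccc9)cc2Oc2cc(Br)cc(OCc9ccccc9)c2OCc9ccccc9)cc(OCc9ccccc9)c1Oc1cc(OCc9ccccc9)c(OCc9ccccc9)c(OCc9ccccc9)c1 | intermediate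
36 | octadeca-O-benzyl ether of the target (every hydroxyl of rings A to G as a benzyl ether) | c9ccccc9COc1cc(OCc9ccccc9)c(Oc2cc(OCc9ccccc9)c(Oc3cc(OCc9ccccc9)c(OCc9ccccc9)c(OCc9ccccc9)c3Oc3cc(OCc9ccccc9)c(OCc9ccccc9)c(Oc4cc(OCc9ccccc9)c(OCc9ccccc9)c(OCc9ccccc9)c4Oc4cc(OCc9ccccc9)c(Oc5cc(OCc9ccccc9)c(OCc9ccccc9)c(OCc9ccccc9)c5)c(OCc9ccccc9)c4)c3)c(OCc9ccccc9)c2)c(OCc9ccccc9)c1 | intermediate
37 | CNP0130704.0, heptameric aryl ether of rings A to G with eighteen free hydroxyls | Oc1cc(O)c(Oc2cc(O)c(Oc3cc(O)c(O)c(O)c3Oc3cc(O)c(O)c(Oc4cc(O)c(O)c(O)c4Oc4cc(O)c(Oc5cc(O)c(O)c(O)c5)c(O)c4)c3)c(O)c2)c(O)c1 | target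

**Step count and risk**
Total steps: 25. Longest linear sequence: 13 steps (from 21: steps 12 to 19 and 21 to 25).

Steps most likely to fail:

1. Step 9 (Claisen cyclisation to ring B; step 22 runs the same chemistry). Once the proton between ester and ketone is removed, the ester carbon is part of an enolate and a weak electrophile. The second deprotonation at the vinylogous methyl group may be incomplete with a silylamide base. The dienolate may also expel the ring A phenoxide instead of closing. The fallback blocks the acidic position with a removable ester; it sets out from phenol 11 and acyl imidazole 14 and returns at 16. Phenol 11 is alkylated with dimethyl chloromalonate (K2CO3, acetone) to dimethyl 2-[3,4,5-tris(benzyloxy)-2-bromophenoxy]malonate F1. Its sodium enolate (NaH, THF) is acylated with 14 to dimethyl 2-[3,4,5-tris(benzyloxy)-2-bromophenoxy]-2-{(E)-3-[2,4,6-tris(benzyloxy)phenoxy]but-2-enoyl}malonate F2, which has no proton between the carbonyl groups. LiN(SiMe3)2 can then only deprotonate the methyl group, and Dieckmann-type closure onto one malonate ester should give methyl 1-[3,4,5-tris(benzyloxy)-2-bromophenoxy]-2,6-dioxo-4-[2,4,6-tris(benzyloxy)phenoxy]cyclohex-3-ene-1-carboxylate F3. Krapcho dealkoxycarbonylation (LiCl, wet DMSO, heat) removes the blocking ester with aromatisation to 16.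

2. Step 24 (union of 20 and 35). Ligand exchange at copper may be slow for a doubly ortho-substituted phenoxide of high molecular weight, so that conversion stalls and the bromide is reduced. The fallback changes the aryl partner and the mechanism; it sets out from 35 and 20 and returns at 36. Bromide 35 is converted (n-BuLi, B(OiPr)3, THF, −78 °C; aq. NH4Cl) into [3,4-bis(benzyloxy)-5-(3,4,5-tris(benzyloxy)-2-{3,5-bis(benzyloxy)-4-[3,4,5-tris(benzyloxy)phenoxy]phenoxy}phenoxy)phenyl]boronic acid F4. F4 is joined to phenol 20 by oxidative Chan–Lam–Evans coupling (Cu(OAc)2, pyridine, 4 Å molecular sieves, CH2Cl2, air, rt) to give 36.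

3. Step 8 (C-acylation to the keto ester; step 21 likewise). The ester enolate may act as a base toward the vinylogous methyl group of the acyl imidazole, or add in conjugate fashion with loss of phenoxide, instead of attacking the acyl carbon. The fallback replaces acylation by aldol addition and oxidation; it sets out from esters 6 and 13 and returns at 15. Ester 6 is reduced (i-Bu2AlH, CH2Cl2, −78 °C) to (E)-3-[2,4,6-tris(benzyloxy)phenoxy]but-2-en-1-ol F5 and oxidised (MnO2, CH2Cl2) to (E)-3-[2,4,6-tris(benzyloxy)phenoxy]but-2-enal F6. The lithium enolate of 13 (LiN(SiMe3)2, THF, −78 °C) adds to F6 to give methyl (E)-2-[3,4,5-tris(benzyloxy)-2-bromophenoxy]-3-hydroxy-5-[2,4,6-tris(benzyloxy)phenoxy]hex-4-enoate F7 (racemic mixture of diastereomers). Dess–Martin oxidation (NaHCO3, CH2Cl2) gives 15.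

Further compounds
F1 | step 9 | dimethyl 2-[3,4,5-tris(benzyloxy)-2-bromophenoxy]malonate | COC(=O)C(Oc1cc(OCc9ccccc9)c(OCc9ccccc9)c(OCc9ccccc9)c1Br)C(=O)OC
F2 | step 9 | dimethyl 2-[3,4,5-tris(benzyloxy)-2-bromophenoxy]-2-{(E)-3-[2,4,6-tris(benzyloxy)phenoxy]but-2-enoyl}malonate | COC(=O)C(Oc1cc(OCc9ccccc9)c(OCc9ccccc9)c(OCc9ccccc9)c1Br)(C(=O)OC)C(=O)/C=C(\C)Oc1c(OCc9ccccc9)cc(OCc9ccccc9)cc1OCc9ccccc9
F3 | step 9 | methyl 1-[3,4,5-tris(benzyloxy)-2-bromophenoxy]-2,6-dioxo-4-[2,4,6-tris(benzyloxy)phenoxy]cyclohex-3-ene-1-carboxylate (racemic) | COC(=O)C1(Oc2cc(OCc9ccccc9)c(OCc9ccccc9)c(OCc9ccccc9)c2Br)C(=O)CC(Oc2c(OCc9ccccc9)cc(OCc9ccccc9)cc2OCc9ccccc9)=CC1=O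
F4 | step 24 | [3,4-bis(benzyloxy)-5-(3,4,5-tris(benzyloxy)-2-{3,5-bis(benzyloxy)-4-[3,4,5-tris(benzyloxy)phenoxy]phenoxy}phenoxy)phenyl]boronic acid | c9ccccc9COc1cc(Oc2c(OCc9ccccc9)c(OCc9ccccc9)c(OCc9ccccc9)cc2Oc2cc(B(O)O)cc(OCc9ccccc9)c2OCc9ccccc9)cc(OCc9ccccc9)c1Oc1cc(OCc9ccccc9)c(OCc9ccccc9)c(OCc9ccccc9)c1
F5 | step 8 | (E)-3-[2,4,6-tris(benzyloxy)phenoxy]but-2-en-1-ol | OC/C=C(\C)Oc1c(OCc9ccccc9)cc(OCc9ccccc9)cc1OCc9ccccc9
F6 | step 8 | (E)-3-[2,4,6-tris(benzyloxy)phenoxy]but-2-enal | O=C/C=C(\C)Oc1c(OCc9ccccc9)cc(OCc9ccccc9)cc1OCc9ccccc9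
F7 | step 8 | methyl (E)-2-[3,4,5-tris(benzyloxy)-2-bromophenoxy]-3-hydroxy-5-[2,4,6-tris(benzyloxy)phenoxy]hex-4-enoate (racemic mixture of diastereomers) | COC(=O)C(Oc1cc(OCc9ccccc9)c(OCc9ccccc9)c(OCc9ccccc9)c1Br)C(O)/C=C(\C)Oc1c(OCc9ccccc9)cc(OCc9ccccc9)cc1OCc9ccccc9
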